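The earlier runs and the new flask stem from a simulated flask with made-up constants, noise included.

Late in the north-west run the free electrophile is still falling, from 10.1% at 3.00 h to 2.6% at 6.00 h. The flask asked about has the same nucleophile charge as that run but less buffer base.

| flask | electrophile | nucleophile | buffer base | buffer acid | remark | time |
|---|---|---|---|---|---|---|
| east | 10 mM | 2 equiv | 0.20 equiv (fed, over 4.0 min) | 0.30 equiv | run made earlier |  |
| south-east | 10 mM | 4.5 equiv | 0.20 equiv (fed, over 4.0 min) | 0.30 equiv | run made earlier |  |
| north-west | 10 mM | 3 equiv | 0.30 equiv (fed, over 4.0 min) | 0.30 equiv | run made earlier |  |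
| flask | 10 mM | 3.00 equiv | 0.200 equiv (fed, over 4.0 min) | 0.300 equiv |  | 5.0 h |

| run | time / h | electrophile / % | target / % |
|---|---|---|---|
| east | 0.500 | 53.9 | 16.4 |
| east | 0.833 | 38.9 | 18.4 |
| east | 1.50 | 23.6 | 21.8 |
| east | 3.00 | 12.6 | 18.4 |
| east | 6.00 | 5.4 | 11.9 |
| south-east | 1.33 | 14.0 | 22.3 |
| south-east | 2.50 | 5.0 | 9.3 |
| south-east | 4.00 | 0.9 | 3.9 |
| south-east | 5.00 | 1.5 | 2.0 |
| south-east | 6.00 | 0 | 3.5 |
| north-west | 0.500 | 46.8 | 21.2 |
| north-west | 0.833 | 33.0 | 23.2 |
| north-west | 1.50 | 21.3 | 21.7 |
| north-west | 3.00 | 10.1 | 16.0 |
| north-west | 6.00 | 2.6 | 3.9 |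

(scatter of a reading: 1 percentage point)

- a reading or a percentage of target counts all its forms, free or not
- the earlier runs do not show the pH; that part of a forecast is a guess
- a reading of electrophile is of its free form alone

* part of the electrophile that has reacted at 5.0 h
* pH of the solution at 5.0 h

In the flask the electrophile is the limiting reagent, so its balance is the one to write. Down the north-west table, free electrophile plus target is 68.0% in the first row and 6.50% in the last, which leaves 93.5% of the charge in forms not read.

The last two rows give the late loss constant λ, the pseudo-first-order rate at which free electrophile disappears: the logarithm of their ratio over the time between them, 0.452 h⁻¹. It is a reading, and each of the two rows carries a scatter of 1 percentage point. The reckoning here assumes that each step using electrophile pairs two dissolved species. On that assumption, with the equivalents held and the feed set aside, a flask follows the same curve on a clock τ, the time multiplied by its electrophile charge over 10 mM.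

This reckoning also takes λ over to the flask, although the flask's buffer base charge differs from the north-west run's: carried on from the north-west 3.00 h row, λ leaves 4.09% free in the flask, so by this estimate 95.9% has reacted. The forecast, a separate judgement, stands lower at 95.3%, with pH 6: “The base is probably exhausted, so the solution is mildly acidic.”

    electrophile + nucleophile → acid + target + leaving group (k = 0.00952 M⁻¹ s⁻¹)
    protonated nucleophile ⇌ nucleophile + acid, settled at all times (K = 5.00 × 10⁻¹⁰ M)
    buffer acid ⇌ buffer base + acid, settled at all times (K = 7.90 × 10⁻⁹ M)
    electrophile + target ⇌ idle adduct, settled at all times (K = 23.1 M⁻¹)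
    nucleophile + target → over-reaction product (k = 0.0117 M⁻¹ s⁻¹)
    2 electrophile → homo dimer (k = 0.0143 M⁻¹ s⁻¹)

The flask gives 96.5% reacted, with 3.5% free against the 4.09% reckoned, and pH 9.38. By 2.50 h the flask's electrophile stood at 10.5%, homo dimer, counted by the electrophile it holds, at 36.0% and over-reaction product at 34.9%. By 5.00 h homo dimer had reached 37.1%, while free nucleophile, still 34.5% of its charge, went on turning target into over-reaction product, with target at 8.82% and over-reaction product at 50.5%. The neighbour flask with 2.5 mM of electrophile and the flask's equivalents sits at τ = 1.25 h after 5.0 h, where λ run back from the north-west 3.00 h row gives 22.3% free, and that neighbour holds 22.9% free.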